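**Plan**

Numbering used: ring A = C1(O-angeloyl)–C2–C3–C4(Me)–C5(Me)–C10; ring B = C5–C6=C7(side chain C11)–C8(=O)–C9=C10.
Retrosynthetic cuts, in order: the angelate C–O; C1–O (γ-hydroxylation); C6=C7 (dehydrogenation); C7–C11 (enolate alkylation); C9=C10 and C5–C6 (Michael/aldol annulation); last, C1–C2 and C3–C4 of ring A together ([4+2]).
Enabling feature: C10 is the β-carbon of the ring B enone, so it is a latent ketone carbon, and the adjacent C5 carries the methyl group. The C5=C10 enol ether of that ketone is exactly the double bond left by a Diels–Alder reaction of the diene C1=C10(OSi)–C5(Me)=C4(Me) with a two-carbon dienophile C2=C3, and it is the nucleophile needed to make C5 quaternary.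
Forward order: ring A first (catalytic asymmetric Diels–Alder with an acrylate as ethylene equivalent, ester then excised); ring B second (Mukaiyama–Michael/aldol); then the side chain, C6=C7, C1–OH and the angelate.
Stereochemistry: C4 from the catalyst-controlled cycloaddition; C5 by addition anti to the C4 methyl; C11 from (S)-lactate by SN2 inversion; C1 by axial peracid attack on the trienol ether; angelate geometry from angelic acid.

Key step: step 2

Remark: the facial sense of the oxazaborolidinium catalyst in step 2 is assigned from its binding model for acrylates; if the adduct proves antipodal, the mirror-image catalyst is used and nothing else changes.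

**Step 1**
Reactants: 1 (E)-3-methylpent-3-en-2-one
Product: 2 (E)-triisopropyl[(3-methylpenta-1,3-dien-2-yl)oxy]silane
Conditions: i-Pr3SiOTf, Et3N, CH2Cl2, 0 °C
Reagents that add atoms: triisopropylsilyl trifluoromethanesulfonate, CC(C)[Si](OS(=O)(=O)C(F)(F)F)(C(C)C)C(C)C
Why: Soft enolisation of the methyl ketone (silyl triflate/amine) removes a proton from the acetyl methyl group and should give the cross-conjugated 2-silyloxydiene; no stereocentre is formed and the E geometry of the trisubstituted alkene is kept.

**Step 2**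
Reactants: 2 (E)-triisopropyl[(3-methylpenta-1,3-dien-2-yl)oxy]silane; 3 2,2,2-trifluoroethyl acrylate
Product: 4 2,2,2-trifluoroethyl (1S,2S)-2,3-dimethyl-4-[(triisopropylsilyl)oxy]cyclohex-3-ene-1-carboxylate
Conditions: (R)-3,3-diphenyl-1-(o-tolyl)tetrahydro-1H,3H-pyrrolo[1,2-c][1,3,2]oxazaborole (20 mol%), Tf2NH (16 mol%), CH2Cl2, −78 to −40 °C; chromatography to remove the exo adduct
Reagents that add atoms: none
Why: The protonated oxazaborolidine binds the acrylate carbonyl and the diene C1=C10–C5=C4 adds to C2=C3 in a concerted, asynchronous [4+2] cycloaddition (Lewis acid-catalysed normal-demand Diels–Alder reaction) that makes C1–C2 and C3–C4 in the same step. The closest known reaction type is the cationic oxazaborolidine-catalysed addition of 2-(trialkylsilyloxy)buta-1,3-dienes to 2,2,2-trifluoroethyl acrylate. Ring A closes by intermolecular cycloaddition that is suprafacial on both partners, and the C5=C10 double bond it leaves is the regiodefined tetrasubstituted silyl enol ether needed in step 5. C3 is set by the catalyst, whose aryl group on the carbinol carbon covers one face of the s-trans acrylate so that the diene meets the Re face of the α-carbon, and C4 is set relative to C3 by the endo transition state together with the E geometry of the diene, which puts the C4 methyl cis to the ester. Regiochemistry (ester on C3, next to C4) is secured by the 2-silyloxy group and the terminal methyl, which both place the largest HOMO coefficient on C1, the carbon that bonds to the acrylate β-carbon. Endo and enantiofacial selectivity are both needed because C3 is later erased, so the minor exo adduct (which would end as the C4 enantiomer) is removed by chromatography, and any Z diene stays behind because it cannot reach the s-cis conformation.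

**Step 3**
Reactants: 4 2,2,2-trifluoroethyl (1S,2S)-2,3-dimethyl-4-[(triisopropylsilyl)oxy]cyclohex-3-ene-1-carboxylate
Product: 5 (1S,2S)-2,3-dimethyl-4-[(triisopropylsilyl)oxy]cyclohex-3-ene-1-carbaldehyde
Conditions: i-Bu2AlH (1.05 equiv), CH2Cl2, −78 °C; aqueous sodium potassium tartrate
Reagents that add atoms: none
Why: Partial reduction of the activated ester by the aluminium hydride should stop at the aluminium hemiacetal at −78 °C and give the aldehyde on work-up, the silyl enol ether being inert; epimerisation at C3 is without consequence because this carbon becomes a methylene group in step 4.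

**Step 4**
Reactants: 5 (1S,2S)-2,3-dimethyl-4-[(triisopropylsilyl)oxy]cyclohex-3-ene-1-carbaldehyde
Product: 6 [(3S)-2,3-dimethylcyclohex-1-en-1-yl]oxy(triisopropyl)silane
Conditions: [RhCl(cod)]2 (2.5 mol%), Ph2P(CH2)3PPh2 (5 mol%), diglyme, 160 °C
Reagents that add atoms: none
Why: Rhodium-catalysed decarbonylation (insertion into the formyl C–H bond, CO extrusion, C–H reductive elimination) removes the activating group of the dienophile and leaves C3 as CH2; the C4 stereocentre is not involved.

**Step 5**
Reactants: 6 [(3S)-2,3-dimethylcyclohex-1-en-1-yl]oxy(triisopropyl)silane; 7 but-3-en-2-one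
Product: 10 (4aR,5S)-4a,5-dimethyl-4,4a,5,6,7,8-hexahydronaphthalen-2(3H)-one, via silyl enol ether 8 (not isolated), via 1,5-diketone 9 (not isolated)
Conditions: Tf2NH (5 mol%), CH2Cl2, −78 °C; then TsOH·H2O, PhMe, 90 °C
Reagents that add atoms: none
Why: Mukaiyama–Michael addition of the tetrasubstituted silyl enol ether to the enone, then acid-mediated hydrolysis and aldol condensation (Robinson annulation), should close ring B; the quaternary C5 is set by attack of the enone anti to the C4 methyl, which allylic strain with the C5 methyl holds pseudoaxial, so the two methyl groups end cis.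

**Step 6**
Reactants: 11 methyl (S)-lactate
Product: 12 methyl (2S)-2-{[(trifluoromethyl)sulfonyl]oxy}propanoate
Conditions: Tf2O, 2,6-lutidine, CH2Cl2, −78 to 0 °C
Reagents that add atoms: trifluoromethanesulfonic anhydride, O=S(=O)(OS(=O)(=O)C(F)(F)F)C(F)(F)F
Why: O-Sulfonylation of the secondary alcohol with a hindered pyridine base forms the triflate without touching the C–O bond at the stereocentre, so the (S) configuration of the lactate is retained.

**Step 7**
Reactants: 10 (4aR,5S)-4a,5-dimethyl-4,4a,5,6,7,8-hexahydronaphthalen-2(3H)-one; 12 methyl (2S)-2-{[(trifluoromethyl)sulfonyl]oxy}propanoate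
Product: 14 methyl (2S)-2-[(2S,8S,8aR)-8,8a-dimethyl-3-oxo-1,2,3,5,6,7,8,8a-octahydronaphthalen-2-yl]propanoate, via lithium dienolate 13 (not isolated)
Conditions: LiN(i-Pr)2 (1.05 equiv), THF, −78 °C; then 12, −78 to −30 °C
Reagents that add atoms: none
Why: Kinetic deprotonation at C7 gives the cross-conjugated dienolate, which should displace the triflate in an SN2 enolate alkylation with inversion at the lactate carbon, making C11 (S) (the descriptor is unchanged because the substituent ranking changes); the C7 centre (electrophile expected on the face opposite the angular methyl) is erased in step 8.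

**Step 8**
Reactants: 14 methyl (2S)-2-[(2S,8S,8aR)-8,8a-dimethyl-3-oxo-1,2,3,5,6,7,8,8a-octahydronaphthalen-2-yl]propanoate
Product: 15 methyl (2S)-2-[(8S,8aS)-8,8a-dimethyl-3-oxo-3,5,6,7,8,8a-hexahydronaphthalen-2-yl]propanoate
Conditions: DDQ (1.2 equiv), 1,4-dioxane, 100 °C
Reagents that add atoms: none
Why: Quinone dehydrogenation of the enone under neutral conditions should proceed through the cross-conjugated C7 enol and hydride abstraction from C6, giving the cross-conjugated dienone and removing the C7 stereocentre while C11 is untouched.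

**Step 9**
Reactants: 15 methyl (2S)-2-[(8S,8aS)-8,8a-dimethyl-3-oxo-3,5,6,7,8,8a-hexahydronaphthalen-2-yl]propanoate
Product: 16 methyl (2S)-2-[(8S,8aS)-3-[(tert-butyldimethylsilyl)oxy]-8,8a-dimethyl-6,7,8,8a-tetrahydronaphthalen-2-yl]propanoate
Conditions: t-BuMe2SiOTf, Et3N, CH2Cl2, 0 °C
Reagents that add atoms: tert-butyldimethylsilyl trifluoromethanesulfonate, CC(C)(C)[Si](C)(C)OS(=O)(=O)C(F)(F)F
Why: Silyl triflate/amine enolisation of the cross-conjugated dienone removes a γ-proton from C1, the only position in conjugation with the activated carbonyl, and should give the linear trienol silyl ether (C6=C7, C8=C9, C10=C1); no stereocentre is formed.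

**Step 10**
Reactants: 16 methyl (2S)-2-[(8S,8aS)-3-[(tert-butyldimethylsilyl)oxy]-8,8a-dimethyl-6,7,8,8a-tetrahydronaphthalen-2-yl]propanoate
Product: 17 methyl (2S)-2-[(5R,8S,8aS)-5-hydroxy-8,8a-dimethyl-3-oxo-3,5,6,7,8,8a-hexahydronaphthalen-2-yl]propanoate
Conditions: mCPBA, NaHCO3, CH2Cl2, −20 °C; aqueous citric acid work-up
Reagents that add atoms: 3-chloroperoxybenzoic acid, O=C(OO)c1cccc(Cl)c1
Why: Vinylogous Rubottom oxidation, in which the peracid attacks the electron-rich terminus C1 of the trienol ether and collapse regenerates the dienone; stereoelectronically preferred axial attack on the chair-like ring A (the course known for peracid oxidation of steroidal 3,5-dienol ethers to 6β-alcohols) should place the hydroxyl on the face of the C5 methyl, i.e. (1R) in the numbering of the plan.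

**Step 11**
Reactants: 17 methyl (2S)-2-[(5R,8S,8aS)-5-hydroxy-8,8a-dimethyl-3-oxo-3,5,6,7,8,8a-hexahydronaphthalen-2-yl]propanoate; 18 angelic acid
Product: 20 (1R,4S,4aS)-6-[(2S)-1-methoxy-1-oxopropan-2-yl]-4,4a-dimethyl-7-oxo-1,2,3,4,4a,7-hexahydronaphthalen-1-yl (Z)-2-methylbut-2-enoate, via mixed anhydride 19 (not isolated)
Conditions: 18, 2,4,6-trichlorobenzoyl chloride, Et3N, PhMe, 25 °C; then 17, 70 °C
Reagents that add atoms: none
Why: Acylation through the mixed anhydride of angelic acid with 2,4,6-trichlorobenzoic acid (Yamaguchi-type esterification run without a nucleophilic catalyst) should transfer the angeloyl group with retention at C1 and without Z-to-E isomerisation of the acid.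

**Compound list**

1 | (E)-3-methylpent-3-en-2-one | C/C=C(\C)C(C)=O | starting material
2 | (E)-triisopropyl[(3-methylpenta-1,3-dien-2-yl)oxy]silane | C/C=C(\C)C(=C)O[Si](C(C)C)(C(C)C)C(C)C | intermediate
3 | 2,2,2-trifluoroethyl acrylate | C=CC(=O)OCC(F)(F)F | starting material
4 | 2,2,2-trifluoroethyl (1S,2S)-2,3-dimethyl-4-[(triisopropylsilyl)oxy]cyclohex-3-ene-1-carboxylate | O=C(OCC(F)(F)F)[C@H]1CCC(O[Si](C(C)C)(C(C)C)C(C)C)=C(C)[C@H]1C | intermediate
5 | (1S,2S)-2,3-dimethyl-4-[(triisopropylsilyl)oxy]cyclohex-3-ene-1-carbaldehyde | O=C[C@H]1CCC(O[Si](C(C)C)(C(C)C)C(C)C)=C(C)[C@H]1C | intermediate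
6 | [(3S)-2,3-dimethylcyclohex-1-en-1-yl]oxy(triisopropyl)silane | C[C@H]1CCCC(O[Si](C(C)C)(C(C)C)C(C)C)=C1C | intermediate
7 | but-3-en-2-one (methyl vinyl ketone) | CC(=O)C=C | starting material
8 | (2R,3S)-2,3-dimethyl-2-{3-[(triisopropylsilyl)oxy]but-2-en-1-yl}cyclohexan-1-one (E/Z mixture at the enol ether) | C[C@H]1CCCC(=O)[C@]1(C)CC=C(C)O[Si](C(C)C)(C(C)C)C(C)C | intermediate
9 | (2R,3S)-2,3-dimethyl-2-(3-oxobutyl)cyclohexan-1-one | C[C@H]1CCCC(=O)[C@]1(C)CCC(C)=O | intermediate
10 | (4aR,5S)-4a,5-dimethyl-4,4a,5,6,7,8-hexahydronaphthalen-2(3H)-one | O=C1CC[C@]2(C)[C@@H](C)CCCC2=C1 | intermediate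
11 | methyl (S)-lactate | C[C@H](O)C(=O)OC | starting material
12 | methyl (2S)-2-{[(trifluoromethyl)sulfonyl]oxy}propanoate | C[C@H](OS(=O)(=O)C(F)(F)F)C(=O)OC | intermediate
13 | lithium (4aR,5S)-4a,5-dimethyl-4,4a,5,6,7,8-hexahydronaphthalen-2-olate (cross-conjugated dienolate of 10) | [Li+].[O-]C1=CC[C@]2(C)[C@@H](C)CCCC2=C1 | intermediate
14 | methyl (2S)-2-[(2S,8S,8aR)-8,8a-dimethyl-3-oxo-1,2,3,5,6,7,8,8a-octahydronaphthalen-2-yl]propanoate (expected major C7 epimer shown) | O=C1C=C2CCC[C@H](C)[C@@]2(C)C[C@H]1[C@H](C)C(=O)OC | intermediate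
15 | methyl (2S)-2-[(8S,8aS)-8,8a-dimethyl-3-oxo-3,5,6,7,8,8a-hexahydronaphthalen-2-yl]propanoate | O=C1C=C2CCC[C@H](C)[C@@]2(C)C=C1[C@H](C)C(=O)OC | intermediate
16 | methyl (2S)-2-[(8S,8aS)-3-[(tert-butyldimethylsilyl)oxy]-8,8a-dimethyl-6,7,8,8a-tetrahydronaphthalen-2-yl]propanoate | CC(C)(C)[Si](C)(C)OC1=CC2=CCC[C@H](C)[C@@]2(C)C=C1[C@H](C)C(=O)OC | intermediate
17 | methyl (2S)-2-[(5R,8S,8aS)-5-hydroxy-8,8a-dimethyl-3-oxo-3,5,6,7,8,8a-hexahydronaphthalen-2-yl]propanoate | O[C@@H]1CC[C@H](C)[C@@]2(C)C=C([C@H](C)C(=O)OC)C(=O)C=C12 | intermediate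
18 | angelic acid, (Z)-2-methylbut-2-enoic acid | C/C=C(/C)C(=O)O | starting material
19 | (Z)-2-methylbut-2-enoic 2,4,6-trichlorobenzoic anhydride | C/C=C(/C)C(=O)OC(=O)c1c(Cl)cc(Cl)cc1Cl | intermediate
20 | (1R,4S,4aS)-6-[(2S)-1-methoxy-1-oxopropan-2-yl]-4,4a-dimethyl-7-oxo-1,2,3,4,4a,7-hexahydronaphthalen-1-yl (Z)-2-methylbut-2-enoate | C/C=C(/C)C(=O)O[C@@H]1CC[C@H](C)[C@@]2(C)C=C([C@H](C)C(=O)OC)C(=O)C=C12 | target

**Step count**

Total steps: 11. Longest linear sequence: 10 (steps 1–5 and 7–11, from compound 1).

**Steps most likely to fail**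

1. Step 7. E2 elimination of the secondary triflate by the basic dienolate, or O-alkylation, may outrun C-alkylation, and excess base could erode C11. The fallback brings the propanoate in with the annulation partner; it sets out from 6 and comes back at 14. Methyl (R)-3-bromo-2-methylpropanoate is treated with Zn and LiCl in THF to give the zinc reagent (R)-(3-methoxy-2-methyl-3-oxopropyl)zinc bromide F1. Acylation of F1 with acetyl chloride under Pd(PPh3)4 catalysis gives methyl (2S)-2-methyl-4-oxopentanoate F2. α-Methylenation on the more substituted side (paraformaldehyde, N-methylanilinium trifluoroacetate, THF, 65 °C) gives methyl (2S)-2-methyl-3-methylidene-4-oxopentanoate F3. Mukaiyama–Michael addition of 6 to F3 (Tf2NH cat., CH2Cl2, −78 °C) gives the silyl enol ether methyl (2S)-2-{1-[(1R,2S)-1,2-dimethyl-6-oxocyclohexyl]-3-[(triisopropylsilyl)oxy]but-2-en-2-yl}propanoate F4. Acidic work-up hydrolyses it to the diketo ester methyl (2S)-3-acetyl-4-[(1R,2S)-1,2-dimethyl-6-oxocyclohexyl]-2-methylbutanoate F5, and aldol condensation of F5 (TsOH·H2O, PhMe, 90 °C) gives 14.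

2. Step 10. Facial selectivity of the peracid at C1 may be poor, because ring A is more flexible than the steroid ring on which the precedent rests; attack at C9 is a lesser leak. The fallback uses an inverting esterification so that either C1 epimer is usable; it sets out from 16 and comes back at 20. The oxidation is run as in step 10, and the 1α-epimer methyl (2S)-2-[(5S,8S,8aS)-5-hydroxy-8,8a-dimethyl-3-oxo-3,5,6,7,8,8a-hexahydronaphthalen-2-yl]propanoate F6 is separated from 17 by chromatography. F6 is esterified with 18 under Mitsunobu conditions (PPh3, diisopropyl azodicarboxylate, PhMe, 0 °C), which forms the C1–O bond by SN2 displacement with inversion and gives 20 directly.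

3. Step 8. Enolisation towards the tertiary C7–H may be slow, which would let dehydrogenation on the C1/C2 side and over-oxidation compete. The fallback is a Saegusa–Ito dehydrogenation; it sets out from 14 and comes back at 15. Kinetic deprotonation at C7 with LiN(SiMe3)2 in the presence of Me3SiCl (THF, −78 °C) gives the cross-conjugated silyl dienol ether methyl (2S)-2-[(8S,8aR)-8,8a-dimethyl-3-[(trimethylsilyl)oxy]-1,5,6,7,8,8a-hexahydronaphthalen-2-yl]propanoate F7. Pd(OAc)2 (MeCN, 25 °C) converts F7 into 15 by β-hydride elimination from C6.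

**Further compounds**

F1 | step 7 | (R)-(3-methoxy-2-methyl-3-oxopropyl)zinc bromide | Br[Zn]C[C@H](C)C(=O)OC
F2 | step 7 | methyl (2S)-2-methyl-4-oxopentanoate | CC(=O)C[C@H](C)C(=O)OC
F3 | step 7 | methyl (2S)-2-methyl-3-methylidene-4-oxopentanoate | C=C(C(C)=O)[C@H](C)C(=O)OC
F4 | step 7 | methyl (2S)-2-{1-[(1R,2S)-1,2-dimethyl-6-oxocyclohexyl]-3-[(triisopropylsilyl)oxy]but-2-en-2-yl}propanoate | C[C@H]1CCCC(=O)[C@]1(C)CC(=C(C)O[Si](C(C)C)(C(C)C)C(C)C)[C@H](C)C(=O)OC
F5 | step 7 | methyl (2S)-3-acetyl-4-[(1R,2S)-1,2-dimethyl-6-oxocyclohexyl]-2-methylbutanoate | C[C@H]1CCCC(=O)[C@]1(C)CC(C(C)=O)[C@H](C)C(=O)OC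
F6 | step 10 | methyl (2S)-2-[(5S,8S,8aS)-5-hydroxy-8,8a-dimethyl-3-oxo-3,5,6,7,8,8a-hexahydronaphthalen-2-yl]propanoate | O[C@H]1CC[C@H](C)[C@@]2(C)C=C([C@H](C)C(=O)OC)C(=O)C=C12
F7 | step 8 | methyl (2S)-2-[(8S,8aR)-8,8a-dimethyl-3-[(trimethylsilyl)oxy]-1,5,6,7,8,8a-hexahydronaphthalen-2-yl]propanoate | C[Si](C)(C)OC1=C([C@H](C)C(=O)OC)C[C@]2(C)[C@@H](C)CCCC2=C1
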